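**Retrosynthetic overview**
1. Target ⇒ one three-component operation that cuts C9′–C4, C1–C5 and C10–O together: (+)-germacrene A + an o-quinone methide (from 2,4-diformylphloroglucinol and isovaleraldehyde) + water. The cyclopentane and the cycloheptane are both created in this last step.
2. (+)-Germacrene A ⇒ McMurry closure of C1=C10 in an acyclic (4E)-keto-enal (ten-membered ring, formed second to last).
3. Keto-enal ⇒ Claisen rearrangement (sets E-C4=C5, adds C1/C2) of an allylic alcohol ⇒ isopropenyl addition to (3R)-3-isopropenyl-6-oxoheptanal.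
4. Keto-aldehyde ⇒ (+)-limonene 1,2-oxide, which supplies C5–C10, C14, the isopropenyl group and the only pre-existing stereocentre (C7).
5. Ring order: ten-membered carbocycle first, then the five- and seven-membered rings together; the arene is bought.

Assumption: 2,4,6-trihydroxybenzene-1,3-dicarbaldehyde is bought as a catalogue building block; atom labels C1–C15 follow guaiane/germacrane numbering and C9′ is the benzylic carbon.

**Step 1**
Reactants: 1 (4R)-limonene 1,2-oxide [(+)-limonene oxide, cis/trans mixture]
Product: 3 (3R)-6-oxo-3-(prop-1-en-2-yl)heptanal, via limonene-1,2-diol 2 (not isolated)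
Conditions: H5IO6 (1.1 equiv), THF/H2O 3:1, 0 °C → rt, 3 h
Reagents that add atoms: water, O
Why: Aqueous periodic acid hydrolyses the trisubstituted epoxide to the diol and cleaves it in the same pot (Malaprade glycol cleavage), both epoxide diastereomers converging on one keto-aldehyde; the 1,1-disubstituted alkene is inert and the stereocentre that becomes C7 is not touched.

**Step 2**
Reactants: 3 (3R)-6-oxo-3-(prop-1-en-2-yl)heptanal
Product: 4 (5R)-7-hydroxy-8-methyl-5-(prop-1-en-2-yl)non-8-en-2-one (about 1:1 at C7)
Conditions: 2-bromopropene (2 equiv), CrCl2 (4 equiv), NiCl2 (2 mol %), DMF, 25 °C, 12 h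
Reagents that add atoms: 2-bromopropene, CC(Br)=C
Why: Nozaki–Hiyama–Kishi alkenylation: the alkenylchromium(III) reagent adds to aldehydes but not to methyl ketones, so only the aldehyde reacts; the new carbinol centre forms unselectively and is erased in step 3.

**Step 3**
Reactants: 4 (5R)-7-hydroxy-8-methyl-5-(prop-1-en-2-yl)non-8-en-2-one
Product: 6 (4E,7R)-4-methyl-10-oxo-7-(prop-1-en-2-yl)undec-4-enal, via allyl vinyl ether 5 (not isolated)
Conditions: ethyl vinyl ether (solvent), Hg(OAc)2 (10 mol %), reflux, 24 h; concentrate; PhMe, sealed tube, 130 °C, 6 h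
Reagents that add atoms: ethyl vinyl ether, C=COCC
Why: Hg(II)-catalysed transvinylation gives the allyl vinyl ether, whose Claisen [3,3] rearrangement through a chair with the carbinol substituent equatorial delivers the E-trisubstituted C4=C5 alkene (typically ≥ 9:1 E:Z) from either carbinol epimer and adds C2 and the C1 aldehyde; ketone and isopropenyl are spectators.

**Step 4**
Reactants: 6 (4E,7R)-4-methyl-10-oxo-7-(prop-1-en-2-yl)undec-4-enal
Product: 7 (+)-germacrene A [(1E,5E,8R)-1,5-dimethyl-8-(prop-1-en-2-yl)cyclodeca-1,5-diene]
Conditions: TiCl3(DME)1.5 (10 equiv), Zn–Cu (25 equiv), DME, 80 °C, syringe-pump addition of 6 over 24 h (final 2 mM); pentane/aq. K2CO3 work-up; AgNO3–SiO2, 0 °C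
Reagents that add atoms: none
Why: McMurry carbonyl coupling: titanium-mediated reductive coupling of the C1 aldehyde with the C10 methyl ketone under high dilution closes the ten-membered ring as the C1=C10 alkene; the coupling is not E/Z-selective, so 7 is separated from its 1(10)Z isomer on AgNO3–silica, the temperature stays below the onset of Cope rearrangement to β-elemene, and no stereocentre is formed.

**Step 5**
Reactants: 7 (+)-germacrene A; 8 2,4,6-trihydroxybenzene-1,3-dicarbaldehyde; 9 3-methylbutanal
Product: 12 5-[(1R)-1-[(1S,3aR,4R,7R,8aS)-4-hydroxy-1,4-dimethyl-7-(prop-1-en-2-yl)decahydroazulen-1-yl]-3-methylbutyl]-2,4,6-trihydroxybenzene-1,3-dicarbaldehyde (target CNP0594576.1), via o-quinone methide 10 (not isolated), via guaian-10-yl cation zwitterion 11 (not isolated)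
Conditions: 8 (1.2 equiv), 9 (1.5 equiv, syringe pump 6 h), EDDA (20 mol %), NaOAc (0.5 equiv), HFIP/H2O 9:1, 0 → 25 °C, dark, 16 h; preparative HPLC
Reagents that add atoms: water, O (the equivalent released in the condensation of 8 with 9 is taken up again at C10)
Why: Proposed new method: EDDA-catalysed Knoevenagel condensation of 8 with 9 gives o-quinone methide 10, whose exocyclic carbon bonds to C4 on the outer face of the strained 4,5-alkene while C5 bonds across the ring to C1 (guaiane-mode transannular cyclization that closes the five- and seven-membered rings together) and water captures the tertiary C10 cation 11 on its outer face; anti addition across both E-alkenes in the parallel conformer (C14 on the β face, C15 on the α face) translates the resident 7R centre into 1R,4S,5S,10R (trans ring fusion), and 9′R results when 10 is attacked with its isobutyl chain anti to C5 and its arene over the C15/C6 edge; the closest known reaction types are the o-quinone methide Michael addition/transannular cation capture of bicyclogermacrene and caryophyllene in phloroglucinol–terpene adduct chemistry and the acid- or epoxide-triggered germacrene-to-guaiane cyclization.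

**Compound list**
1 | (4R)-limonene 1,2-oxide (cis/trans mixture) | CC(=C)[C@@H]1CCC2(C)OC2C1 | starting material
2 | (4R)-1-methyl-4-(prop-1-en-2-yl)cyclohexane-1,2-diol | CC(=C)[C@@H]1CCC(C)(O)C(O)C1 | intermediate (not isolated)
3 | (3R)-6-oxo-3-(prop-1-en-2-yl)heptanal | O=CC[C@@H](CCC(C)=O)C(C)=C | intermediate
4 | (5R)-7-hydroxy-8-methyl-5-(prop-1-en-2-yl)non-8-en-2-one (C7 epimers) | CC(=O)CC[C@H](CC(O)C(C)=C)C(C)=C | intermediate
5 | (5R)-7-(ethenyloxy)-8-methyl-5-(prop-1-en-2-yl)non-8-en-2-one | CC(=O)CC[C@H](CC(OC=C)C(C)=C)C(C)=C | intermediate (not isolated)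
6 | (4E,7R)-4-methyl-10-oxo-7-(prop-1-en-2-yl)undec-4-enal | CC(=O)CC[C@H](C/C=C(\C)CCC=O)C(C)=C | intermediate
7 | (+)-germacrene A, (1E,5E,8R)-1,5-dimethyl-8-(prop-1-en-2-yl)cyclodeca-1,5-diene | C=C(C)[C@@H]1CC/C(C)=C/CC/C(C)=C/C1 | intermediate
8 | 2,4,6-trihydroxybenzene-1,3-dicarbaldehyde (2,4-diformylphloroglucinol) | O=Cc1c(O)cc(O)c(C=O)c1O | starting material
9 | 3-methylbutanal (isovaleraldehyde) | CC(C)CC=O | starting material
10 | (5E)-2,4-dihydroxy-5-(3-methylbutylidene)-6-oxocyclohexa-1,3-diene-1,3-dicarbaldehyde (o-quinone methide) | CC(C)C/C=C1/C(=O)C(C=O)=C(O)C(C=O)=C1O | intermediate (not isolated)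
11 | guaian-10-yl cation / phenolate zwitterion carrying the C4–C9′ and C1–C5 bonds | C=C(C)[C@@H]1CC[C+](C)[C@@H]2CC[C@](C)([C@@H](CC(C)C)c3c([O-])c(C=O)c(O)c(C=O)c3O)[C@H]2C1 | intermediate (not isolated)
12 | 5-[(1R)-1-[(1S,3aR,4R,7R,8aS)-4-hydroxy-1,4-dimethyl-7-(prop-1-en-2-yl)decahydroazulen-1-yl]-3-methylbutyl]-2,4,6-trihydroxybenzene-1,3-dicarbaldehyde | C=C(C)[C@@H]1CC[C@@](C)(O)[C@@H]2CC[C@](C)([C@@H](CC(C)C)c3c(O)c(C=O)c(O)c(C=O)c3O)[C@H]2C1 | target

**Total step count:** 5
**Longest linear sequence:** 5 steps (1 → 3 → 4 → 6 → 7 → 12)

**Steps most likely to fail**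

Step 5 is the main risk. Electrophiles normally enter germacrene A at C1 (eudesmane-mode closure), and hetero-Diels–Alder chromans across either ring alkene are the other expected products. The guaiane-mode adduct 12 may therefore be a minor component, accompanied by its cis-fused, other trans-fused and C9′-epimeric isomers, and must be separated by HPLC. Compound 7 can also be lost to acid-induced cyclization before it is intercepted. The fallback sets out from 8 and 9. They are condensed with benzenesulfinic acid (HCO2H/H2O, rt) to the crystalline benzylic sulfone F1. F1 and 7 are then combined in HFIP/H2O at −20 → 0 °C and NaHCO3 is added. Base-triggered 1,4-elimination of sulfinate releases 10 slowly, with no amine, free aldehyde or acid present, so the cascade can be run cold and hydrogen-bond or Lewis-acid additives can be screened for site selectivity. This does not remove the intrinsic site-selectivity problem; it only widens the conditions that can be tried. The fallback comes back to the route at 12.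

Step 4 may give mainly the 1(10)Z isomer, oligomers, or material lost by Cope rearrangement at the temperature needed for deoxygenation. The fallback sets out from 6. Titanium(III) pinacol coupling at 25 °C (TiCl3(DME)1.5, Zn–Cu, DME, high dilution) stops at the trans-1,2-diol F2, the usual outcome for ten-membered rings, which is separated from any cis-diol. Thiophosgene/DMAP converts it into the cyclic thionocarbonate F3. Corey–Winter elimination with 1,3-dimethyl-2-phenyl-1,3,2-diazaphospholidine at 40 °C is a stereospecific syn-elimination that can only give the E-alkene. The fallback comes back to the route at 7.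

Step 3 may suffer from sluggish transvinylation of the hindered allylic alcohol or from decomposition during thermolysis. The fallback sets out from 4. Johnson orthoester Claisen rearrangement (triethyl orthoacetate, cat. propionic acid, 140 °C) gives the keto ester F4 with the same E-selectivity. LiAlH4 reduces both carbonyls to the diol F5, and Swern oxidation of both alcohols returns the keto-aldehyde. The fallback comes back to the route at 6.

**Further compounds**
F1 | step 5 | 2,4,6-trihydroxy-5-[3-methyl-1-(phenylsulfonyl)butyl]benzene-1,3-dicarbaldehyde (racemic) | O=Cc1c(O)c(C=O)c(O)c(C(CC(C)C)S(=O)(=O)c2ccccc2)c1O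
F2 | step 4 | (5E,8R)-1,5-dimethyl-8-(prop-1-en-2-yl)cyclodec-5-ene-1,2-diol, 1,2-trans (one of the two trans diastereomers drawn; the one with both carbinol centres inverted behaves alike) | C=C(C)[C@@H]1CC[C@](C)(O)[C@@H](O)CC/C(C)=C/C1
F3 | step 4 | cyclic thionocarbonate of the trans-1,2-diol (1,3-dioxolane-2-thione fused at C1/C10) | C=C(C)[C@@H]1CC[C@](C)(OC(=S)O2)[C@@H]2CC/C(C)=C/C1
F4 | step 3 | ethyl (4E,7R)-4-methyl-10-oxo-7-(prop-1-en-2-yl)undec-4-enoate | CCOC(=O)CC/C(C)=C/C[C@@H](CCC(C)=O)C(C)=C
F5 | step 3 | (4E,7R)-4-methyl-7-(prop-1-en-2-yl)undec-4-ene-1,10-diol (C10 epimers) | OCCC/C(C)=C/C[C@@H](CCC(C)O)C(C)=C
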